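**Retrosynthetic overview**

1. The target is epiafzelechin-(4β→8)-ent-epiafzelechin-(4α→8)-epiafzelechin: upper and lower units 2R,3R, middle unit 2S,3S, both interflavan bonds 3,4-trans. The last step is global O-debenzylation of the dodecabenzyl trimer.
2. Upper C4–C8 bond: Me3SiOSO2CF3 coupling of a (2R,3R) C4-(2-ethoxyethoxy) monomer with the perbenzylated dimer. Lower C4–C8 bond: the same coupling of the (2S,3S) C4-activated monomer with the (2R,3R) monomer. Each new C4 centre forms anti to the neighbouring 3-OBn.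
3. Both C4-activated monomers come from DDQ oxidation of the two mirror-image tetra-O-benzyl 2,3-cis-flavans.
4. Both cis-flavans come from one achiral 3-benzyloxyflav-2-ene by a chiral phosphoric acid/Hantzsch ester transfer hydrogenation run with either catalyst antipode (new reaction; sets C2 and C3).
5. Rings A and B are bought. Ring C is the only ring made (flavylium salt from a salicylaldehyde and an α-benzyloxy ketone, then hydride at C4), before any stereocentre exists.

Assumption: the (R)-acid is taken to give the (2R,3R) flavan and the (S)-acid its mirror image; the sense is read off the first run by chiral HPLC and, if reversed, the two acids change places between steps 4 and 5.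

**Route**

Step 1
Reactants: 1 4-(benzyloxy)phenylmagnesium bromide (1.0 M in THF); 2 2-(benzyloxy)-N-methoxy-N-methylacetamide
Product: 3 2-(benzyloxy)-1-[4-(benzyloxy)phenyl]ethan-1-one
Conditions: THF, 0 to 25 °C, 2 h; then 1 M aq. HCl
Reagents that add atoms: none
Why: Weinreb ketone synthesis; the chelated tetrahedral adduct stops the Grignard addition at the ketone stage.

Step 2
Reactants: 3 2-(benzyloxy)-1-[4-(benzyloxy)phenyl]ethan-1-one; 4 2,4-bis(benzyloxy)-6-hydroxybenzaldehyde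
Product: 6 3,5,7-tris(benzyloxy)-2-[4-(benzyloxy)phenyl]chromenylium tetrafluoroborate, via chalcone 5 (not isolated)
Conditions: 48% aq. HBF4 (3 equiv), AcOH, 25 °C, 16 h; precipitate with Et2O
Reagents that add atoms: tetrafluoroboric acid, [H+].F[B-](F)(F)F
Why: Robinson flavylium synthesis: acid-mediated aldol condensation at the activated methylene, then cyclodehydration of the 2-hydroxychalcone closes ring C as an achiral, crystalline salt.

Step 3
Reactants: 6 3,5,7-tris(benzyloxy)-2-[4-(benzyloxy)phenyl]chromenylium tetrafluoroborate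
Product: 7 3,5,7-tris(benzyloxy)-2-[4-(benzyloxy)phenyl]-4H-chromene
Conditions: NaBH4 (1.1 equiv), dry MeCN, -20 to 0 °C; aq. NaHCO3; filter through Al2O3 (basic); use at once
Reagents that add atoms: none
Why: Borohydride reduction of a flavylium salt in aprotic solvent delivers hydride to C4 and gives the neutral, achiral flav-2-ene; any 2H-isomer from C2 attack should be funnelled into 7 by acid-catalysed enol ether isomerisation in step 4.

Step 4
Reactants: 7 3,5,7-tris(benzyloxy)-2-[4-(benzyloxy)phenyl]-4H-chromene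
Product: 9 (2R,3R)-3,5,7-tris(benzyloxy)-2-[4-(benzyloxy)phenyl]chromane, via oxocarbenium ion 8 (not isolated)
Conditions: Hantzsch ester (diethyl 2,6-dimethyl-1,4-dihydropyridine-3,5-dicarboxylate, 1.3 equiv), (R)-3,3'-bis(2,4,6-triisopropylphenyl)-1,1'-binaphthyl-2,2'-diyl hydrogen phosphate [(R)-TRIP, 5 mol%], dry toluene, 40 °C, 36 h, Ar, dark; recrystallise
Reagents that add atoms: none
Why: Proposed new method: asymmetric transfer hydrogenation of a tetrasubstituted 3-alkoxy-4H-chromene enol ether; the chiral acid protonates C3 reversibly to give a 2-arylchroman-2-ylium/phosphate contact ion pair that racemises at C3 through 7, the phosphate holds the N-H of the Hantzsch ester and passes hydride to C2 of the matched (3R)-cation anti to the 3-OBn group (pushed pseudoaxial by A(1,2) strain against the coplanar 2-aryl group), so C2 and C3 are fixed together in one dynamic kinetic step as the 2,3-cis isomer; closest known reaction types are the chiral phosphoric acid/Hantzsch ester cascade reduction of 2,3-disubstituted quinolines to cis-tetrahydroquinolines and phosphoric-acid protonation of enol ethers in asymmetric spiroacetalisation.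

Step 5
Reactants: 7 3,5,7-tris(benzyloxy)-2-[4-(benzyloxy)phenyl]-4H-chromene
Product: 11 (2S,3S)-3,5,7-tris(benzyloxy)-2-[4-(benzyloxy)phenyl]chromane, via oxocarbenium ion 10 (not isolated)
Conditions: Hantzsch ester (diethyl 2,6-dimethyl-1,4-dihydropyridine-3,5-dicarboxylate, 1.3 equiv), (S)-3,3'-bis(2,4,6-triisopropylphenyl)-1,1'-binaphthyl-2,2'-diyl hydrogen phosphate [(S)-TRIP, 5 mol%], dry toluene, 40 °C, 36 h, Ar, dark; recrystallise
Reagents that add atoms: none
Why: Proposed new method: the mirror-image run of step 4, in which the (S)-phosphate selects the (3S)-cation and delivers hydride to C2 anti to 3-OBn by the same protonation/ion-pair hydride transfer mechanism; closest known reaction type as in step 4.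

Step 6
Reactants: 11 (2S,3S)-3,5,7-tris(benzyloxy)-2-[4-(benzyloxy)phenyl]chromane
Product: 13 (2S,3S,4R)-3,5,7-tris(benzyloxy)-2-[4-(benzyloxy)phenyl]-4-(2-ethoxyethoxy)chromane, via flavan-4-ylium hydroquinolate ion pair 12 (not isolated)
Conditions: DDQ (2,3-dichloro-5,6-dicyano-1,4-benzoquinone, 2 equiv), 2-ethoxyethanol (5 equiv), CH2Cl2, 25 °C, 2 h; aq. NaHCO3
Reagents that add atoms: 2-ethoxyethanol, CCOCCO
Why: DDQ benzylic oxidation: the quinone abstracts hydride from C4 (activated by the dialkoxy ring A) to give the C4 cation paired with the hydroquinone monoanion, and the alcohol traps it anti to 3-OBn, giving the 3,4-trans (4α) ether.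

Step 7
Reactants: 13 (2S,3S,4R)-3,5,7-tris(benzyloxy)-2-[4-(benzyloxy)phenyl]-4-(2-ethoxyethoxy)chromane; 9 (2R,3R)-3,5,7-tris(benzyloxy)-2-[4-(benzyloxy)phenyl]chromane (3 equiv, excess recovered)
Product: 15 octa-O-benzyl-ent-epiafzelechin-(4α→8)-epiafzelechin [upper unit 2S,3S,4S; lower unit 2R,3R], via flavan-4-ylium triflate 14 (not isolated)
Conditions: Me3SiOSO2CF3 (TMSOTf, 0.3 equiv), CH2Cl2, -78 °C, 1 h; Et3N quench
Reagents that add atoms: none
Why: Lewis-acid Friedel–Crafts interflavan coupling: the silyl triflate ionises the C4 ether to the flavan-4-ylium triflate, which is attacked by C8 of the excess nucleophile (more reactive than C6) on the face anti to the β-3-OBn group, setting the 4α (3,4-trans) centre.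

Step 8
Reactants: 9 (2R,3R)-3,5,7-tris(benzyloxy)-2-[4-(benzyloxy)phenyl]chromane
Product: 17 (2R,3R,4S)-3,5,7-tris(benzyloxy)-2-[4-(benzyloxy)phenyl]-4-(2-ethoxyethoxy)chromane, via flavan-4-ylium hydroquinolate ion pair 16 (not isolated)
Conditions: DDQ (2,3-dichloro-5,6-dicyano-1,4-benzoquinone, 2 equiv), 2-ethoxyethanol (5 equiv), CH2Cl2, 25 °C, 2 h; aq. NaHCO3
Reagents that add atoms: 2-ethoxyethanol, CCOCCO
Why: The same DDQ benzylic oxidation as step 6 in the mirror-image series, with the alcohol trapping the C4 cation anti to the α-3-OBn group to give the 4β (3,4-trans) ether.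

Step 9
Reactants: 17 (2R,3R,4S)-3,5,7-tris(benzyloxy)-2-[4-(benzyloxy)phenyl]-4-(2-ethoxyethoxy)chromane; 15 octa-O-benzyl-ent-epiafzelechin-(4α→8)-epiafzelechin (1.5 equiv)
Product: 19 dodeca-O-benzyl-epiafzelechin-(4β→8)-ent-epiafzelechin-(4α→8)-epiafzelechin [upper unit 2R,3R,4R; middle unit 2S,3S,4R; lower unit 2R,3R], via flavan-4-ylium triflate 18 (not isolated)
Conditions: Me3SiOSO2CF3 (TMSOTf, 0.3 equiv), CH2Cl2, -78 to -40 °C, 2 h; Et3N quench
Reagents that add atoms: none
Why: Lewis-acid Friedel–Crafts interflavan coupling: the flavan-4-ylium triflate formed from the ether is attacked by C8 of the upper unit of the dimer (the position para to an alkoxy group with the least hindrance, as in procyanidin trimer syntheses) anti to the α-3-OBn group, giving the 4β centre.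

Step 10
Reactants: 19 dodeca-O-benzyl-epiafzelechin-(4β→8)-ent-epiafzelechin-(4α→8)-epiafzelechin
Product: 20 epiafzelechin-(4β→8)-ent-epiafzelechin-(4α→8)-epiafzelechin (CNP0191553.2)
Conditions: H2 (1 atm), Pd(OH)2/C, THF/MeOH/H2O (20:1:1), 25 °C, 12 h; filter, lyophilise, Sephadex LH-20
Reagents that add atoms: none
Why: Neutral hydrogenolysis cleaves all twelve benzyl ethers without touching the acid-labile interflavan bonds or any stereocentre.

**Compound list**

1 | 4-(benzyloxy)phenylmagnesium bromide | Br[Mg]c1ccc(OCc2ccccc2)cc1 | starting material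
2 | 2-(benzyloxy)-N-methoxy-N-methylacetamide | CON(C)C(=O)COCc1ccccc1 | starting material
3 | 2-(benzyloxy)-1-[4-(benzyloxy)phenyl]ethan-1-one | O=C(COCc1ccccc1)c1ccc(OCc2ccccc2)cc1 | intermediate
4 | 2,4-bis(benzyloxy)-6-hydroxybenzaldehyde | O=Cc1c(O)cc(OCc2ccccc2)cc1OCc1ccccc1 | starting material
5 | (E)-2-(benzyloxy)-3-[2,4-bis(benzyloxy)-6-hydroxyphenyl]-1-[4-(benzyloxy)phenyl]prop-2-en-1-one (chalcone, not isolated) | O=C(c1ccc(OCc2ccccc2)cc1)/C(OCc1ccccc1)=C\c1c(O)cc(OCc2ccccc2)cc1OCc1ccccc1 | intermediate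
6 | 3,5,7-tris(benzyloxy)-2-[4-(benzyloxy)phenyl]chromenylium tetrafluoroborate | c1(-c2ccc(OCc3ccccc3)cc2)[o+]c2cc(OCc3ccccc3)cc(OCc3ccccc3)c2cc1OCc1ccccc1.F[B-](F)(F)F | intermediate
7 | 3,5,7-tris(benzyloxy)-2-[4-(benzyloxy)phenyl]-4H-chromene | C1(c2ccc(OCc3ccccc3)cc2)=C(OCc2ccccc2)Cc2c(OCc3ccccc3)cc(OCc3ccccc3)cc2O1 | intermediate
8 | (3R)-3,5,7-tris(benzyloxy)-2-[4-(benzyloxy)phenyl]chroman-2-ylium cation, ion-paired with the (R)-phosphate (not isolated) | C(c1ccccc1)Oc1cc(OCc2ccccc2)c2c(c1)[O+]=C(c1ccc(OCc3ccccc3)cc1)[C@H](OCc1ccccc1)C2 | intermediate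
9 | (2R,3R)-3,5,7-tris(benzyloxy)-2-[4-(benzyloxy)phenyl]chromane (tetra-O-benzylepiafzelechin) | C(c1ccccc1)Oc1cc(OCc2ccccc2)c2c(c1)O[C@H](c1ccc(OCc3ccccc3)cc1)[C@H](OCc1ccccc1)C2 | intermediate
10 | (3S)-3,5,7-tris(benzyloxy)-2-[4-(benzyloxy)phenyl]chroman-2-ylium cation, ion-paired with the (S)-phosphate (not isolated) | C(c1ccccc1)Oc1cc(OCc2ccccc2)c2c(c1)[O+]=C(c1ccc(OCc3ccccc3)cc1)[C@@H](OCc1ccccc1)C2 | intermediate
11 | (2S,3S)-3,5,7-tris(benzyloxy)-2-[4-(benzyloxy)phenyl]chromane (tetra-O-benzyl-ent-epiafzelechin) | C(c1ccccc1)Oc1cc(OCc2ccccc2)c2c(c1)O[C@@H](c1ccc(OCc3ccccc3)cc1)[C@@H](OCc1ccccc1)C2 | intermediate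
12 | (2S,3S)-3,5,7-tris(benzyloxy)-2-[4-(benzyloxy)phenyl]chroman-4-ylium 2,3-dichloro-5,6-dicyano-4-hydroxyphenolate (ion pair, not isolated) | C(c1ccccc1)Oc1ccc(cc1)[C@@H]1Oc2cc(OCc3ccccc3)cc(OCc3ccccc3)c2[CH+][C@@H]1OCc1ccccc1.[O-]c1c(Cl)c(Cl)c(O)c(C#N)c1C#N | intermediate
13 | (2S,3S,4R)-3,5,7-tris(benzyloxy)-2-[4-(benzyloxy)phenyl]-4-(2-ethoxyethoxy)chromane (2,3-cis-3,4-trans, 4α-ether) | C(c1ccccc1)Oc1ccc(cc1)[C@@H]1Oc2cc(OCc3ccccc3)cc(OCc3ccccc3)c2[C@@H](OCCOCC)[C@@H]1OCc1ccccc1 | intermediate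
14 | (2S,3S)-3,5,7-tris(benzyloxy)-2-[4-(benzyloxy)phenyl]chroman-4-ylium trifluoromethanesulfonate (ion pair, not isolated) | C(c1ccccc1)Oc1ccc(cc1)[C@@H]1Oc2cc(OCc3ccccc3)cc(OCc3ccccc3)c2[CH+][C@@H]1OCc1ccccc1.[O-]S(=O)(=O)C(F)(F)F | intermediate
15 | octa-O-benzyl-ent-epiafzelechin-(4α→8)-epiafzelechin (upper 2S,3S,4S; lower 2R,3R) | c1c(OCc3ccccc3)cc(OCc3ccccc3)c2c1O[C@@H](c1ccc(OCc3ccccc3)cc1)[C@@H](OCc1ccccc1)[C@@H]2c1c(OCc3ccccc3)cc(OCc3ccccc3)c2c1O[C@H](c1ccc(OCc3ccccc3)cc1)[C@H](OCc1ccccc1)C2 | intermediate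
16 | (2R,3R)-3,5,7-tris(benzyloxy)-2-[4-(benzyloxy)phenyl]chroman-4-ylium 2,3-dichloro-5,6-dicyano-4-hydroxyphenolate (ion pair, not isolated) | C(c1ccccc1)Oc1ccc(cc1)[C@H]1Oc2cc(OCc3ccccc3)cc(OCc3ccccc3)c2[CH+][C@H]1OCc1ccccc1.[O-]c1c(Cl)c(Cl)c(O)c(C#N)c1C#N | intermediate
17 | (2R,3R,4S)-3,5,7-tris(benzyloxy)-2-[4-(benzyloxy)phenyl]-4-(2-ethoxyethoxy)chromane (2,3-cis-3,4-trans, 4β-ether) | C(c1ccccc1)Oc1ccc(cc1)[C@H]1Oc2cc(OCc3ccccc3)cc(OCc3ccccc3)c2[C@H](OCCOCC)[C@H]1OCc1ccccc1 | intermediate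
18 | (2R,3R)-3,5,7-tris(benzyloxy)-2-[4-(benzyloxy)phenyl]chroman-4-ylium trifluoromethanesulfonate (ion pair, not isolated) | C(c1ccccc1)Oc1ccc(cc1)[C@H]1Oc2cc(OCc3ccccc3)cc(OCc3ccccc3)c2[CH+][C@H]1OCc1ccccc1.[O-]S(=O)(=O)C(F)(F)F | intermediate
19 | dodeca-O-benzyl-epiafzelechin-(4β→8)-ent-epiafzelechin-(4α→8)-epiafzelechin (upper 2R,3R,4R; middle 2S,3S,4R; lower 2R,3R) | C(c5ccccc5)Oc1ccc([C@H]2Oc3cc(OCc5ccccc5)cc(OCc5ccccc5)c3[C@H](c3c(OCc5ccccc5)cc(OCc5ccccc5)c4c3O[C@@H](c3ccc(OCc5ccccc5)cc3)[C@@H](OCc5ccccc5)[C@@H]4c3c(OCc5ccccc5)cc(OCc5ccccc5)c4c3O[C@H](c3ccc(OCc5ccccc5)cc3)[C@H](OCc5ccccc5)C4)[C@H]2OCc5ccccc5)cc1 | intermediate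
20 | epiafzelechin-(4β→8)-ent-epiafzelechin-(4α→8)-epiafzelechin (upper 2R,3R,4R; middle 2S,3S,4R; lower 2R,3R) | Oc1ccc([C@H]2Oc3cc(O)cc(O)c3[C@H](c3c(O)cc(O)c4c3O[C@@H](c3ccc(O)cc3)[C@@H](O)[C@@H]4c3c(O)cc(O)c4c3O[C@H](c3ccc(O)cc3)[C@H](O)C4)[C@H]2O)cc1 | target

**Totals and risks**

Total step count: 10. Longest linear sequence: 8 (steps 1, 2, 3, 5, 6, 7, 9, 10).

**Step 4 (and its mirror image, step 5), the new reaction.** Possible failures are slow turnover because the Hantzsch pyridine buffers the acid, modest ee or cis/trans ratio, acid-induced disproportionation of 7 into flavan and flavylium ion, and ring opening by traces of water. The fallback sets out from 7 and uses known chemistry. Kursanov–Parnes ionic hydrogenation (Et3SiH, CF3CO2H, CH2Cl2, -40 °C) reduces the enol ether, with the same axial hydride delivery expected to favour cis, to give racemic cis-3,5,7-tris(benzyloxy)-2-[4-(benzyloxy)phenyl]chromane F1 after removal of any trans isomer on silica. Preparative SFC on a chiral stationary phase then splits F1 into its two enantiomers, which are 9 and 11, so the fallback comes back at 9 and 11. Nothing is wasted, because the route consumes both antipodes.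

**Step 9, the trimer-forming coupling.** Possible failures are self-condensation of 17 through its own free C8, attack at the C6 positions of 15, and Lewis-acid scission of the existing interflavan bond. The fallback reverses the order of assembly so that the nucleophile is always a cheap monomer in excess. It sets out from 17 and 11. Coupling them (Me3SiOSO2CF3, CH2Cl2, -78 °C, 3 equiv of 11) gives octa-O-benzyl-epiafzelechin-(4β→8)-ent-epiafzelechin F2. Oxidation of its only remaining C4 methylene (lower unit) with DDQ and 2-ethoxyethanol gives the dimeric electrophile octa-O-benzyl-epiafzelechin-(4β→8)-[4α-(2-ethoxyethoxy)-ent-epiafzelechin] F3. Me3SiOSO2CF3 coupling of F3 with excess 9 at its C8 comes back at 19.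

**Step 2, flavylium formation.** Possible failures are benzyl ether loss or C-benzyl migration on the phloroglucinol ring under strong acid, and a low yield of the salt. The fallback sets out from 3 and makes the C4–C4a bond by Friedel–Crafts chemistry on a phenol instead of by aldol chemistry on the aldehyde. Heating 3 with N,N-dimethylformamide dimethyl acetal (neat, 100 °C) gives the enaminone (Z)-2-(benzyloxy)-1-[4-(benzyloxy)phenyl]-3-(dimethylamino)prop-2-en-1-one F4. Brief treatment of F4 with purchased 3,5-bis(benzyloxy)phenol (Oc1cc(OCc2ccccc2)cc(OCc2ccccc2)c1) in AcOH with HBF4 alkenylates the phenol ortho to the hydroxyl and closes ring C onto the ketone, coming back at 6.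

**Further compounds**

F1 | step 4 | racemic cis-3,5,7-tris(benzyloxy)-2-[4-(benzyloxy)phenyl]chromane (1:1 mixture of 9 and 11) | C(c1ccccc1)Oc1cc(OCc2ccccc2)c2c(c1)O[C@H](c1ccc(OCc3ccccc3)cc1)[C@H](OCc1ccccc1)C2.C(c1ccccc1)Oc1cc(OCc2ccccc2)c2c(c1)O[C@@H](c1ccc(OCc3ccccc3)cc1)[C@@H](OCc1ccccc1)C2
F2 | step 9 | octa-O-benzyl-epiafzelechin-(4β→8)-ent-epiafzelechin | C(c5ccccc5)Oc1ccc([C@H]2Oc3cc(OCc5ccccc5)cc(OCc5ccccc5)c3[C@H](c3c(OCc5ccccc5)cc(OCc5ccccc5)c4c3O[C@@H](c3ccc(OCc5ccccc5)cc3)[C@@H](OCc5ccccc5)C4)[C@H]2OCc5ccccc5)cc1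
F3 | step 9 | octa-O-benzyl-epiafzelechin-(4β→8)-[4α-(2-ethoxyethoxy)-ent-epiafzelechin] | C(c5ccccc5)Oc1ccc([C@H]2Oc3cc(OCc5ccccc5)cc(OCc5ccccc5)c3[C@H](c3c(OCc5ccccc5)cc(OCc5ccccc5)c4c3O[C@@H](c3ccc(OCc5ccccc5)cc3)[C@@H](OCc5ccccc5)[C@@H]4OCCOCC)[C@H]2OCc5ccccc5)cc1
F4 | step 2 | (Z)-2-(benzyloxy)-1-[4-(benzyloxy)phenyl]-3-(dimethylamino)prop-2-en-1-one | O=C(c1ccc(OCc2ccccc2)cc1)/C(OCc1ccccc1)=C/N(C)C
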